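**Retrosynthetic overview**

- The target is the achiral quinone ring C1(=O)–C2(OH)–C3(C22H45)–C4(=O)–C5(OMe)–C6(H). The plan rests on reading the contiguous C1–C4 segment (O, O, alkyl, O) as a squaric acid-derived four-membered ring and C5(OMe)–C6(H) as a 1-methoxyvinyl group.
- Quinone ⇐ benzene-1,2,4-triol (oxidation) ⇐ hydroquinone with isopropyl on O2 and methyl on O5 (selective de-isopropylation), so the two ether oxygens stay distinguishable.
- Hydroquinone ⇐ 4-hydroxy-4-(1-methoxyvinyl)cyclobutenone by thermal ring expansion: the C1–C4 bond of the four-membered ring is broken and C1–C6 is formed.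
- Cyclobutenone ⇐ diisopropyl squarate by two carbonyl additions (1-methoxyvinyllithium, then docosyllithium) with a trifluoroacetate-triggered 1,3-carbonyl transposition that puts docosyl on C3.
- Ring order: the four-membered ring is purchased; the only ring made is the six-membered carbocycle (step 5), which is oxidised to the quinone in step 7.

Key step: step 5

Remark on the chemistry: the target has no stereocentre and no stereogenic double bond, so the achiral compound itself is the "single enantiomer"; the carbinol centre of the intermediates is racemic and is erased in step 5.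

**Step 1**
Reactants: 1 diisopropyl squarate (3,4-diisopropoxycyclobut-3-ene-1,2-dione); 2 methyl vinyl ether
Product: 4 racemic 4-hydroxy-2,3-diisopropoxy-4-(1-methoxyvinyl)cyclobut-2-en-1-one, via 1-methoxyvinyllithium 3 (not isolated)
Conditions: 2 (1.5 equiv), t-BuLi (1.1 equiv), THF, −78 to 0 °C; then 1, THF, −78 °C; sat. aq NH4Cl, −78 °C; Et3N-deactivated silica
Reagents that add atoms: none
Why: α-Lithiation of the vinyl ether followed by 1,2-addition of the vinyllithium to one of the two equivalent squarate carbonyls should stop at mono-addition because the resulting alkoxide deactivates the remaining vinylogous ester carbonyl; the new carbinol centre forms as a racemate and needs no control.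

**Step 2**
Reactants: 4 racemic 4-hydroxy-2,3-diisopropoxy-4-(1-methoxyvinyl)cyclobut-2-en-1-one
Product: 5 racemic 2,3-diisopropoxy-4-(1-methoxyvinyl)-4-(trimethylsilyloxy)cyclobut-2-en-1-one
Conditions: TMSCl, Et3N, DMAP (cat.), CH2Cl2, 0 °C to rt
Reagents that add atoms: chlorotrimethylsilane, C[Si](C)(C)Cl
Why: Standard O-silylation of a tertiary alcohol under basic conditions that spare the enol ether; the silyl ether removes the acidic proton and makes this oxygen a poor leaving group for the next step, and the stereocentre is untouched.

**Step 3**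
Reactants: 5 racemic 2,3-diisopropoxy-4-(1-methoxyvinyl)-4-(trimethylsilyloxy)cyclobut-2-en-1-one; 6 1-bromodocosane
Product: 10 racemic 3-docosyl-2-isopropoxy-4-(1-methoxyvinyl)-4-(trimethylsilyloxy)cyclobut-2-en-1-one, via docosyllithium 7 (not isolated), via lithium alkoxide adduct 8 (not isolated), via tertiary trifluoroacetate 9 (not isolated)
Conditions: 6, Li (1% Na), Et2O, 0 °C to rt; then 5, THF, −78 °C; TFAA (1.05 equiv), −78 °C; sat. aq NaHCO3, −78 to 0 °C
Reagents that add atoms: water, O
Why: Reductive lithiation of the primary bromide gives the alkyllithium, which adds 1,2 to the remaining vinylogous ester carbonyl; O-trifluoroacetylation of the alkoxide makes the new carbinol the only ionisable position, and the 1,3-dialkoxycyclobutenyl cation is hydrolysed at its isopropoxy-bearing terminus with loss of isopropanol (squarate 1,2-addition followed by 1,3-carbonyl transposition), so the transient carbinol centre ends as the docosyl-bearing sp2 carbon and raises no stereochemical issue.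

**Step 4**
Reactants: 10 racemic 3-docosyl-2-isopropoxy-4-(1-methoxyvinyl)-4-(trimethylsilyloxy)cyclobut-2-en-1-one
Product: 11 racemic 3-docosyl-4-hydroxy-2-isopropoxy-4-(1-methoxyvinyl)cyclobut-2-en-1-one
Conditions: TBAF, AcOH (1:1), THF, 0 °C
Reagents that add atoms: none
Why: Fluoride-induced cleavage of the tertiary trimethylsilyl ether, buffered with acetic acid so that neither a free alkoxide (ring opening) nor a strong acid (enol ether hydrolysis, carbinol ionisation) is present; the carbinol centre stays racemic.

**Step 5**
Reactants: 11 racemic 3-docosyl-4-hydroxy-2-isopropoxy-4-(1-methoxyvinyl)cyclobut-2-en-1-one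
Product: 14 3-docosyl-2-isopropoxy-5-methoxybenzene-1,4-diol, via dienylketene 12 (not isolated), via cyclohexa-2,4-dienone 13 (not isolated)
Conditions: degassed toluene, 110 °C, Ar, base-washed glassware
Reagents that add atoms: none
Why: Heating should open the strained cyclobutenone by a thermal 4π conrotatory cleavage of the acyl–carbinol bond (C1–C4) to the hydroxy-substituted dienylketene 12, with release of ring strain as the driving force. A thermal 6π disrotatory electrocyclisation then joins the ketene carbon to the CH2 terminus of the methoxyvinyl group (C1–C6), closing the only new ring, the six-membered carbocycle, as cyclohexa-2,4-dienone 13, and enolisation of its CH2–C=O unit gives the aromatic hydroquinone 14. The closest known reaction type is the Moore rearrangement of 4-alkenyl-4-hydroxycyclobutenones to hydroquinones. No stereocentre is created, and the racemic carbinol centre of 11 becomes an sp2 ring carbon. The step needs torquoselectivity, with the methoxyvinyl group turning inward so that it ends cis to the ketene; the carbinol hydroxyl secures this because a lone-pair donor strongly prefers outward rotation, which also keeps the OH away from the ketene and disfavours butenolide formation. The substitution pattern of the new ring is fixed entirely by the cyclobutenone, so the closure involves no regiochemical choice.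

**Step 6**
Reactants: 14 3-docosyl-2-isopropoxy-5-methoxybenzene-1,4-diol
Product: 15 3-docosyl-5-methoxybenzene-1,2,4-triol
Conditions: BCl3 (1 M in CH2Cl2, 3.5 equiv), CH2Cl2, −78 to 0 °C, Ar; degassed H2O; used crude
Reagents that add atoms: none
Why: Lewis acid ether cleavage: BCl3 dealkylates a secondary (isopropyl) aryl ether by an SN1-like C–O ionisation at or below 0 °C, conditions under which an aryl methyl ether should be retained; no stereocentre is involved.

**Step 7**
Reactants: 15 3-docosyl-5-methoxybenzene-1,2,4-triol
Product: 16 3-docosyl-2-hydroxy-5-methoxycyclohexa-2,5-diene-1,4-dione (target)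
Conditions: FeCl3·6H2O (2.2 equiv), THF/H2O, 0 °C to rt; dil. HCl wash
Reagents that add atoms: none
Why: Two-electron oxidation of the electron-rich benzene-1,2,4-triol by iron(III) should give the 2-hydroxy-1,4-benzoquinone, the para-quinone being the stable tautomer, while the methyl ether and the alkyl chain are inert; no stereocentre is involved.

**Compound list**

1 | diisopropyl squarate (3,4-diisopropoxycyclobut-3-ene-1,2-dione) | CC(C)OC1=C(OC(C)C)C(=O)C1=O | starting material
2 | methyl vinyl ether | COC=C | starting material
3 | 1-methoxyvinyllithium | [Li]C(=C)OC | intermediate (not isolated)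
4 | 4-hydroxy-2,3-diisopropoxy-4-(1-methoxyvinyl)cyclobut-2-en-1-one (racemic) | COC(=C)C1(O)C(=O)C(OC(C)C)=C1OC(C)C | intermediate
5 | 2,3-diisopropoxy-4-(1-methoxyvinyl)-4-(trimethylsilyloxy)cyclobut-2-en-1-one (racemic) | COC(=C)C1(O[Si](C)(C)C)C(=O)C(OC(C)C)=C1OC(C)C | intermediate
6 | 1-bromodocosane | CCCCCCCCCCCCCCCCCCCCCCBr | starting material
7 | docosyllithium | [Li]CCCCCCCCCCCCCCCCCCCCCC | intermediate (not isolated)
8 | lithium 1-docosyl-2,3-diisopropoxy-4-(1-methoxyvinyl)-4-(trimethylsilyloxy)cyclobut-2-en-1-olate (racemic, diastereomer mixture) | CCCCCCCCCCCCCCCCCCCCCCC1([O-])C(OC(C)C)=C(OC(C)C)C1(O[Si](C)(C)C)C(=C)OC.[Li+] | intermediate (not isolated)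
9 | 1-docosyl-2,3-diisopropoxy-4-(1-methoxyvinyl)-4-(trimethylsilyloxy)cyclobut-2-en-1-yl trifluoroacetate (racemic, diastereomer mixture) | CCCCCCCCCCCCCCCCCCCCCCC1(OC(=O)C(F)(F)F)C(OC(C)C)=C(OC(C)C)C1(O[Si](C)(C)C)C(=C)OC | intermediate (not isolated)
10 | 3-docosyl-2-isopropoxy-4-(1-methoxyvinyl)-4-(trimethylsilyloxy)cyclobut-2-en-1-one (racemic) | CCCCCCCCCCCCCCCCCCCCCCC1=C(OC(C)C)C(=O)C1(O[Si](C)(C)C)C(=C)OC | intermediate
11 | 3-docosyl-4-hydroxy-2-isopropoxy-4-(1-methoxyvinyl)cyclobut-2-en-1-one (racemic) | CCCCCCCCCCCCCCCCCCCCCCC1=C(OC(C)C)C(=O)C1(O)C(=C)OC | intermediate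
12 | (3E)-3-docosyl-4-hydroxy-2-isopropoxy-5-methoxyhexa-1,3,5-trien-1-one (dienylketene) | O=C=C(OC(C)C)/C(CCCCCCCCCCCCCCCCCCCCCC)=C(/O)C(=C)OC | intermediate (not isolated)
13 | 3-docosyl-4-hydroxy-2-isopropoxy-5-methoxycyclohexa-2,4-dien-1-one | CCCCCCCCCCCCCCCCCCCCCCC1=C(OC(C)C)C(=O)CC(OC)=C1O | intermediate (not isolated)
14 | 3-docosyl-2-isopropoxy-5-methoxybenzene-1,4-diol | CCCCCCCCCCCCCCCCCCCCCCc1c(O)c(OC)cc(O)c1OC(C)C | intermediate
15 | 3-docosyl-5-methoxybenzene-1,2,4-triol | CCCCCCCCCCCCCCCCCCCCCCc1c(O)c(OC)cc(O)c1O | intermediate
16 | 3-docosyl-2-hydroxy-5-methoxycyclohexa-2,5-diene-1,4-dione | CCCCCCCCCCCCCCCCCCCCCCC1=C(O)C(=O)C=C(OC)C1=O | target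

**Step count**

Total steps: 7. Longest linear sequence: 7 steps, from diisopropyl squarate 1.

**Steps most likely to fail**

Step 5, the ring expansion. The process at risk is the partitioning of the ketene: any inward rotation of the hydroxyl lets it add to the ketene and give a butenolide. The free tertiary α-alkoxyallylic carbinol may also ionise or lose its enol ether on heating before it opens. The fallback sets out from silyl ether 10, omitting step 4, and subjects the O-silylated carbinol itself to the thermolysis in degassed toluene at 110 °C. A siloxy group is likewise an outward-rotating donor but cannot add to the ketene. The product should be the mono-silylated hydroquinone 3-docosyl-2-isopropoxy-5-methoxy-4-(trimethylsilyloxy)phenol F1. K2CO3 in degassed methanol should then remove the silyl group and return the route at 14.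

Step 3, the addition and carbonyl transposition. The process at risk is attack of the anhydride, or of the trifluoroacetic acid it liberates, on the electron-rich 1-methoxyvinyl group (C-acylation or protonolysis). Loss of the silyl group followed by ionisation at the wrong carbinol is a second risk. The fallback avoids the transposition by moving the methoxy group to the vinyl terminus, so that the normal regiochemistry of squarate addition gives the required pattern. It sets out from 1, from 7 (made from 6 as in step 3) and from 2, and comes back at 14.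
- Docosyllithium 7 is added to squarate 1 (THF, −78 °C) to give 4-docosyl-4-hydroxy-2,3-diisopropoxycyclobut-2-en-1-one F2.
- Catalytic conc. HCl in CH2Cl2 should convert this into 3-docosyl-4-isopropoxycyclobut-3-ene-1,2-dione F3.
- Methyl vinyl ether 2 is brominated (Br2, CH2Cl2, −78 °C) to 1,2-dibromo-1-methoxyethane F4 and dehydrobrominated with i-Pr2NEt on warming to (Z)-1-bromo-2-methoxyethene F5.
- Bromine–lithium exchange (t-BuLi, 2 equiv, Et2O/THF, −78 °C) gives (Z)-2-methoxyvinyllithium F6.
- This should add to the more electrophilic carbonyl of the dione, the one next to the isopropoxy-bearing carbon, to give 2-docosyl-4-hydroxy-3-isopropoxy-4-[(Z)-2-methoxyvinyl]cyclobut-2-en-1-one F7.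
- Thermolysis of this carbinol in degassed toluene is a Moore ring expansion that closes onto the methoxy-bearing vinyl carbon. It should give the same hydroquinone 14, and the route continues with step 6.

Step 6, the selective ether cleavage. The process at risk is loss of selectivity: boron bound to the C4 phenoxide can direct demethylation of the neighbouring methoxy group. The unprotected hydroquinone may also oxidise or over-react during the cleavage and work-up. The fallback sets out from 14 and masks both phenols first.
- Ac2O, pyridine and catalytic DMAP should give 3-docosyl-2-isopropoxy-5-methoxy-1,4-phenylene diacetate F8.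
- BCl3 (CH2Cl2, −78 to 0 °C) then cleaves only the isopropyl ether, with aryl acetates and the methyl ether as spectators, to give 3-docosyl-2-hydroxy-5-methoxy-1,4-phenylene diacetate F9.
- K2CO3 in degassed methanol under argon removes both acetates and returns the route at triol 15, which is oxidised as in step 7.

**Further compounds**

F1 | step 5 | 3-docosyl-2-isopropoxy-5-methoxy-4-(trimethylsilyloxy)phenol | CCCCCCCCCCCCCCCCCCCCCCc1c(O[Si](C)(C)C)c(OC)cc(O)c1OC(C)C
F2 | step 3 | 4-docosyl-4-hydroxy-2,3-diisopropoxycyclobut-2-en-1-one (racemic) | CCCCCCCCCCCCCCCCCCCCCCC1(O)C(=O)C(OC(C)C)=C1OC(C)C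
F3 | step 3 | 3-docosyl-4-isopropoxycyclobut-3-ene-1,2-dione | CCCCCCCCCCCCCCCCCCCCCCC1=C(OC(C)C)C(=O)C1=O
F4 | step 3 | 1,2-dibromo-1-methoxyethane (racemic) | COC(Br)CBr
F5 | step 3 | (Z)-1-bromo-2-methoxyethene | CO/C=C\Br
F6 | step 3 | (Z)-2-methoxyvinyllithium | CO/C=C\[Li]
F7 | step 3 | 2-docosyl-4-hydroxy-3-isopropoxy-4-[(Z)-2-methoxyvinyl]cyclobut-2-en-1-one (racemic) | CCCCCCCCCCCCCCCCCCCCCCC1=C(OC(C)C)C(O)(/C=C\OC)C1=O
F8 | step 6 | 3-docosyl-2-isopropoxy-5-methoxy-1,4-phenylene diacetate | CCCCCCCCCCCCCCCCCCCCCCc1c(OC(C)=O)c(OC)cc(OC(C)=O)c1OC(C)C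
F9 | step 6 | 3-docosyl-2-hydroxy-5-methoxy-1,4-phenylene diacetate | CCCCCCCCCCCCCCCCCCCCCCc1c(OC(C)=O)c(OC)cc(OC(C)=O)c1O
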